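## Retrosynthetic overview

- The target is reached from a 4β,10β-dioxygenated trans-guaian-8β-yl veratrate by anti dehydration of the C4 carbinol to the C3=C4 alkene, α-face epoxidation and desilylation.
- The strategy rests on the C1–C5 fusion bond, shared by the cyclopentane (C1–C2–C3–C4–C5) and the cycloheptane (C1–C10–C9–C8–C7–C6–C5). Cutting it leaves a ten-membered germacrane ring, and the 8β-ester and 10β-hydroxyl sit 1,3-cis on the seven-membered ring, so the veratrate carbonyl can bring the C10 oxygen.
- Both carbocycles close in one transannular opening of (4S,5S)-4,5-epoxygermacr-1(10)-en-8-yl veratrate. The epoxide oxygen stays at C4 as a silyl ether and is later removed to make the C3–C4 oxirane.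
- The precursor comes from germacrone by Li/NH3 conjugate reduction, enzymatic ketone reduction, veratroylation and Shi epoxidation.
- Ring order: the ten-membered ring is bought with germacrone; the five- and seven-membered rings form together in step 5; the oxirane comes last (step 8).

Key step: step 5

Remark: germacrane/guaiane numbering is used throughout (C14 = methyl on C10, C15 = methyl on C4, isopropyl on C7); the L-fructose-derived enantiomer of the Shi ketone and a ketoreductase screening panel are assumed to be at hand.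

## Route

Step 1
Reactants: 1 germacrone
Product: 3 (±)-7,11-dihydrogermacrone, via lithium enolate 2 (not isolated)
Conditions: Li (2.2 equiv), t-BuOH (1 equiv), NH3(l)/THF, −78 °C; isoprene, then NH4Cl
Reagents that add atoms: none
Why: Dissolving-metal (Birch-type) conjugate reduction of an α-isopropylidene ketone, as with pulegone: electron transfer and protonation at C11 give the C7–C8 lithium enolate regiospecifically, the isolated trisubstituted alkenes are not reduced, and NH4Cl protonation at C7 gives the racemic saturated ketone without moving the β,γ-alkene into conjugation.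

Step 2
Reactants: 3 (±)-7,11-dihydrogermacrone
Product: 4 (7R,8R)-germacra-1(10)E,4E-dien-8-ol
Conditions: NADPH-dependent ketoreductase (panel hit for the 7R ketone), NADP+ (cat.), i-PrOH, aq. KH2PO4/K2HPO4 buffer pH 7, DMSO (5%), 30 °C
Reagents that add atoms: none
Why: Enzymatic carbonyl reduction run as a kinetic resolution: the enzyme should accept only the 7R ketone and deliver hydride to the face of C8 that gives the 8R carbinol cis to the isopropyl group, at neutral pH where neither C7 nor the β,γ-alkene is disturbed; the untouched 7S ketone is removed by chromatography, so at most half of 3 can be used.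

Step 3
Reactants: 4 (7R,8R)-germacra-1(10)E,4E-dien-8-ol; 5 3,4-dimethoxybenzoyl chloride
Product: 6 (7R,8R)-germacra-1(10)E,4E-dien-8-yl 3,4-dimethoxybenzoate
Conditions: Et3N, DMAP (cat.), CH2Cl2, 0 °C → rt
Reagents that add atoms: 5 3,4-dimethoxybenzoyl chloride, COc1ccc(C(=O)Cl)cc1OC
Why: DMAP-catalysed acylation (nucleophilic catalysis) of the hindered secondary alcohol with the acid chloride touches no stereocentre, and working at or below room temperature avoids Cope rearrangement of the 1,5-diene.

Step 4
Reactants: 6 (7R,8R)-germacra-1(10)E,4E-dien-8-yl 3,4-dimethoxybenzoate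
Product: 7 (4S,5S,7R,8R)-4,5-epoxygermacr-1(10)E-en-8-yl 3,4-dimethoxybenzoate
Conditions: 1,2:4,5-di-O-isopropylidene-β-L-erythro-2,3-hexodiulo-2,6-pyranose (L-series Shi ketone, 0.3 equiv), KHSO5 (as 2KHSO5·KHSO4·K2SO4), K2CO3, Bu4NHSO4, MeCN–dimethoxymethane/aq. Na2B4O7 buffer (pH 10.5), 0 °C
Reagents that add atoms: potassium peroxymonosulfate, [K+].[O-]S(=O)(=O)OO
Why: Shi asymmetric epoxidation: the chiral dioxirane of the L-series ketone transfers oxygen to trans-trisubstituted alkenes through a spiro transition state in the sense that gives S,S epoxides, so C4 and C5 are set by the catalyst acting on the outer face of those ring conformers that carry C15 on the α side, while the 1(10)-alkene is deactivated inductively and screened by the homoallylic aroyloxy group at C8; the acid-labile product is purified on Et3N-deactivated silica.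

Step 5
Reactants: 7 (4S,5S,7R,8R)-4,5-epoxygermacr-1(10)E-en-8-yl 3,4-dimethoxybenzoate
Product: 10 10β-hydroxy-4β-(trimethylsilyloxy)-1αH,5βH,7αH-guaian-8β-yl 3,4-dimethoxybenzoate, via dioxanylium triflate 8 (not isolated), via 10-O-veratroyl isomer 9 (not isolated)
Conditions: TMSOTf (1.1 equiv), 2,6-di-tert-butyl-4-methylpyridine, CH2Cl2, −78 °C; sat. aq. NaHCO3–THF, −78 → 0 °C; then DBU (0.3 equiv), toluene, rt
Reagents that add atoms: trimethylsilyl trifluoromethanesulfonate, C[Si](C)(C)OS(=O)(=O)C(F)(F)F; water, O
Why: Proposed new method: O-silylation of the epoxide makes C5 electrophilic, the C1=C10 π bond displaces the oxygen at C5 from the rear across the ring to form C1–C5 and leave a tertiary cation at C10, and, with no water and only triflate present, the carbonyl oxygen of the C8 veratrate is the one nucleophile within reach and closes the 2-aryl-1,3-dioxan-2-ylium ion 8 onto C10; water then attacks the acyl carbon, and any 10-O-acyl isomer 9 formed in the ring opening is returned to the less hindered secondary ester by DBU-mediated 1,3-acyl migration. The closest known reactions are the acid-induced transannular cyclisation of germacrene 4,5-epoxides to guaiane-4,10-diols and Woodward–Prévost-type acyloxonium capture; their combination on a transannular cation, and the silyl triflate trigger, are untested. The five-membered ring closes exo at the alkene and endo at the epoxide, the seven-membered ring endo at the alkene and exo at the epoxide (one transannular bond serves both), and the transient dioxanylium ring forms as a six-membered ring by carbonyl-oxygen capture of the cation. C5 is set by inversion at the 5S epoxide carbon (H-5β, C4 unchanged as the 4β-silyloxy group), C1 by the fold of the ten-membered ring (H-1α), and C10 by the cis-only dioxanylium bridge from the 8β-oxygen (10β-O, methyl α). The step needs the parallel fold with H-1 anti to H-5, and capture of C10 syn to the new C1–C5 bond in place of anti capture or proton loss: the 4S,5S epoxide holds C15 on the α face, so with the 7β-isopropyl group equatorial the accessible reacting conformer carries C14 on the β face (the crossed alternative would need a boat–boat ring), and the tether, together with the absence of water and nucleophilic anions until the quench, secures the β-face capture.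

Step 6
Reactants: 10 10β-hydroxy-4β-(trimethylsilyloxy)-1αH,5βH,7αH-guaian-8β-yl 3,4-dimethoxybenzoate
Product: 12 4β-hydroxy-10β-(triethylsilyloxy)-1αH,5βH,7αH-guaian-8β-yl 3,4-dimethoxybenzoate, via bis-silyl ether 11 (not isolated)
Conditions: TESOTf, 2,6-lutidine, CH2Cl2, −78 → 0 °C, aq. work-up; then PPTS, MeOH–CH2Cl2, 0 °C
Reagents that add atoms: triethylsilyl trifluoromethanesulfonate, CC[Si](CC)(CC)OS(=O)(=O)C(F)(F)F
Why: Silyl triflate silylation of the only free (C10) tertiary hydroxyl, then selective acid-catalysed methanolysis of the much more labile trimethylsilyl ether beside the triethylsilyl ether, frees the C4 carbinol alone and so tells the two tertiary oxygens apart; no stereocentre is touched.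

Step 7
Reactants: 12 4β-hydroxy-10β-(triethylsilyloxy)-1αH,5βH,7αH-guaian-8β-yl 3,4-dimethoxybenzoate
Product: 14 10β-(triethylsilyloxy)-1αH,5βH,7αH-guai-3-en-8β-yl 3,4-dimethoxybenzoate, via C4 dichlorophosphate 13 (not isolated)
Conditions: POCl3, pyridine, 0 °C → rt
Reagents that add atoms: none
Why: Anti (E2) dehydration through the dichlorophosphate: the 4β-oxygen is cis to H-5, so the ring fusion offers no anti-periplanar hydrogen and pyridine removes H-3α (endocyclic elimination in a cyclopentane) in preference to a methyl hydrogen, while the C10 oxygen is masked as its silyl ether.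

Step 8
Reactants: 14 10β-(triethylsilyloxy)-1αH,5βH,7αH-guai-3-en-8β-yl 3,4-dimethoxybenzoate
Product: 15 3α,4α-epoxy-10β-(triethylsilyloxy)-1αH,5βH,7αH-guaian-8β-yl 3,4-dimethoxybenzoate
Conditions: mCPBA, NaHCO3, CH2Cl2, 0 °C
Reagents that add atoms: 3-chloroperoxybenzoic acid, OOC(=O)c1cccc(Cl)c1
Why: Prilezhaev epoxidation of the trisubstituted cyclopentene: the trans ring fusion puts the envelope flap C1 on the α side and the pseudoaxial allylic hydrogens H-5β and H-2β on the β face, so α-face attack is the staggered, torsionally favoured one, and the silyl group on the 10β-oxygen removes hydrogen-bond delivery to the β face and adds bulk there, which should set C3 and C4 as the α-epoxide.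

Step 9
Reactants: 15 3α,4α-epoxy-10β-(triethylsilyloxy)-1αH,5βH,7αH-guaian-8β-yl 3,4-dimethoxybenzoate
Product: 16 3α,4α-epoxy-10β-hydroxy-1αH,5βH,7αH-guaian-8β-yl 3,4-dimethoxybenzoate (CNP0304846.1)
Conditions: TBAF, AcOH, THF, 0 °C → rt
Reagents that add atoms: none
Why: Fluoride desilylation buffered with acetic acid cleaves the tertiary silyl ether under conditions that leave the epoxide and the aryl ester alone and do not promote acyl migration.

## Compound list

1 | germacrone, (3E,7E)-3,7-dimethyl-10-(propan-2-ylidene)cyclodeca-3,7-dien-1-one | C/C1=C\CC(=C(C)C)C(=O)C/C(C)=C/CC1 | starting material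
2 | lithium C7–C8 enolate of 7,11-dihydrogermacrone | CC(C)C1=C([O-])C/C(C)=C/CC/C(C)=C/C1.[Li+] | intermediate (not isolated)
3 | (±)-7,11-dihydrogermacrone, (3E,7E)-3,7-dimethyl-10-(propan-2-yl)cyclodeca-3,7-dien-1-one, racemic at C7 | CC(C)C1C/C=C(C)/CC/C=C(C)/CC1=O | intermediate
4 | (7R,8R)-germacra-1(10)E,4E-dien-8-ol (isopropyl and hydroxyl cis) | O[C@@H]1C/C(C)=C/CC/C(C)=C/C[C@@H]1C(C)C | intermediate
5 | 3,4-dimethoxybenzoyl chloride (veratroyl chloride) | COc1ccc(C(=O)Cl)cc1OC | starting material
6 | (7R,8R)-germacra-1(10)E,4E-dien-8-yl 3,4-dimethoxybenzoate | COc1ccc(C(=O)O[C@@H]2C/C(C)=C/CC/C(C)=C/C[C@@H]2C(C)C)cc1OC | intermediate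
7 | (4S,5S,7R,8R)-4,5-epoxygermacr-1(10)E-en-8-yl 3,4-dimethoxybenzoate | COc1ccc(C(=O)O[C@@H]2C/C(C)=C/CC[C@]4(C)O[C@H]4C[C@@H]2C(C)C)cc1OC | intermediate (key-step precursor)
8 | 2-(3,4-dimethoxyphenyl)-1,3-dioxan-2-ylium triflate bridging O8 and O10 of 4β-(trimethylsilyloxy)-1αH,5βH-guaiane | COc1ccc(C5O[C@@H]2C[C@](C)([O+]=5)[C@@H]3CC[C@](C)(O[Si](C)(C)C)[C@H]3C[C@@H]2C(C)C)cc1OC.[O-]S(=O)(=O)C(F)(F)F | intermediate (not isolated)
9 | 8β-hydroxy-4β-(trimethylsilyloxy)-1αH,5βH,7αH-guaian-10β-yl 3,4-dimethoxybenzoate (10-O-acyl regioisomer) | O[C@@H]2C[C@](C)(OC(=O)c1ccc(OC)c(OC)c1)[C@@H]3CC[C@](C)(O[Si](C)(C)C)[C@H]3C[C@@H]2C(C)C | intermediate (not isolated)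
10 | (1R,4S,5S,7R,8R,10S)-10β-hydroxy-4β-(trimethylsilyloxy)-1αH,5βH,7αH-guaian-8β-yl 3,4-dimethoxybenzoate | COc1ccc(C(=O)O[C@@H]2C[C@](C)(O)[C@@H]3CC[C@](C)(O[Si](C)(C)C)[C@H]3C[C@@H]2C(C)C)cc1OC | intermediate (key-step product)
11 | 10β-(triethylsilyloxy)-4β-(trimethylsilyloxy)-1αH,5βH,7αH-guaian-8β-yl 3,4-dimethoxybenzoate | COc1ccc(C(=O)O[C@@H]2C[C@](C)(O[Si](CC)(CC)CC)[C@@H]3CC[C@](C)(O[Si](C)(C)C)[C@H]3C[C@@H]2C(C)C)cc1OC | intermediate (not isolated)
12 | (1R,4S,5S,7R,8R,10S)-4β-hydroxy-10β-(triethylsilyloxy)-1αH,5βH,7αH-guaian-8β-yl 3,4-dimethoxybenzoate | COc1ccc(C(=O)O[C@@H]2C[C@](C)(O[Si](CC)(CC)CC)[C@@H]3CC[C@](C)(O)[C@H]3C[C@@H]2C(C)C)cc1OC | intermediate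
13 | 4β-(dichlorophosphoryloxy)-10β-(triethylsilyloxy)-1αH,5βH,7αH-guaian-8β-yl 3,4-dimethoxybenzoate | COc1ccc(C(=O)O[C@@H]2C[C@](C)(O[Si](CC)(CC)CC)[C@@H]3CC[C@](C)(OP(=O)(Cl)Cl)[C@H]3C[C@@H]2C(C)C)cc1OC | intermediate (not isolated)
14 | (1R,5S,7R,8R,10S)-10β-(triethylsilyloxy)-1αH,5βH,7αH-guai-3-en-8β-yl 3,4-dimethoxybenzoate | COc1ccc(C(=O)O[C@@H]2C[C@](C)(O[Si](CC)(CC)CC)[C@@H]3CC=C(C)[C@H]3C[C@@H]2C(C)C)cc1OC | intermediate
15 | (1R,3R,4S,5S,7R,8R,10S)-3α,4α-epoxy-10β-(triethylsilyloxy)-1αH,5βH,7αH-guaian-8β-yl 3,4-dimethoxybenzoate | COc1ccc(C(=O)O[C@@H]2C[C@](C)(O[Si](CC)(CC)CC)[C@@H]3C[C@H]4O[C@@]4(C)[C@H]3C[C@@H]2C(C)C)cc1OC | intermediate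
16 | (1R,3R,4S,5S,7R,8R,10S)-3α,4α-epoxy-10β-hydroxy-1αH,5βH,7αH-guaian-8β-yl 3,4-dimethoxybenzoate (CNP0304846.1) | COc1ccc(C(=O)O[C@@H]2C[C@](C)(O)[C@@H]3C[C@H]4O[C@@]4(C)[C@H]3C[C@@H]2C(C)C)cc1OC | target

## Step count and risks

Total step count: 9. Longest linear sequence: 9 steps, from germacrone (1).

Steps most likely to fail:

1. Step 5 (proposed new method). The C10 cation may lose a proton, or be taken on the α face, before the tethered carbonyl closes on the β face; the macrocycle may also fold through the crossed conformer and give the cis ring fusion. Fallback with known chemistry, setting out from 7 and returning at 10: the same silyl triflate activation with excess 2,6-lutidine (CH2Cl2, −78 → −20 °C) steers the cation to proton loss, the usual outcome of Lewis-acid cyclisations of germacrene 4,5-epoxides. The exocyclic alkene 4β-(trimethylsilyloxy)-1αH,5βH-guai-10(14)-en-8β-yl 3,4-dimethoxybenzoate F1 is separated from its endocyclic isomers. An intramolecular Woodward–Prévost-type iodo-acyloxylation (NIS, CH2Cl2, 0 °C, then aq. NaHCO3) then lets the same cis tether deliver oxygen to C10 of an iodonium ion, giving 10β-hydroxy-14-iodo-4β-(trimethylsilyloxy)-1αH,5βH-guaian-8β-yl 3,4-dimethoxybenzoate F2. Radical deiodination (Bu3SnH, AIBN, toluene, 80 °C), followed by the DBU acyl equilibration of step 5, gives 10.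

2. Step 8. Facial selectivity may be poor: the peracid may prefer the β face of the cyclopentene (anti to C6 at the allylic centre) and give the 3β,4β-epoxide. Fallback setting out from 14 and returning at 15: a halohydrin route, which inverts the facial outcome of any electrophile. NBS in THF–H2O (0 °C) should put the bromonium ion on the face the peracid preferred and bring water to the tertiary C4 from the α face, giving 3β-bromo-4α-hydroxy-10β-(triethylsilyloxy)-1αH,5βH-guaian-8β-yl 3,4-dimethoxybenzoate F3. DBU (CH2Cl2, rt) then closes the oxirane with inversion at C3 to give 15.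

3. Step 4. Site selectivity between the two ring alkenes may be poor, with over-epoxidation, and face control on the mobile macrocycle may be incomplete. Fallback setting out from 3 and returning at 7: the epoxidation is moved to the ketone, where the 1(10)-alkene is β,γ to the carbonyl group and the substrate is still racemic, so that the catalyst-controlled epoxidation also serves as the resolving step. The Shi conditions of step 4 applied to 3 should give (4S,5S,7R)-4,5-epoxy-7,11-dihydrogermacrone F4 and its diastereomer (4S,5S,7S)-4,5-epoxy-7,11-dihydrogermacrone F5, which are separable by chromatography. The ketoreductase of step 2 reduces F4 to (4S,5S,7R,8R)-4,5-epoxygermacr-1(10)E-en-8-ol F6, and acylation with 5 as in step 3 gives 7.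

Further compounds
F1 | step 5 | 4β-(trimethylsilyloxy)-1αH,5βH,7αH-guai-10(14)-en-8β-yl 3,4-dimethoxybenzoate | COc1ccc(C(=O)O[C@@H]2CC(=C)[C@@H]3CC[C@](C)(O[Si](C)(C)C)[C@H]3C[C@@H]2C(C)C)cc1OC
F2 | step 5 | 10β-hydroxy-14-iodo-4β-(trimethylsilyloxy)-1αH,5βH,7αH-guaian-8β-yl 3,4-dimethoxybenzoate | COc1ccc(C(=O)O[C@@H]2C[C@](CI)(O)[C@@H]3CC[C@](C)(O[Si](C)(C)C)[C@H]3C[C@@H]2C(C)C)cc1OC
F3 | step 8 | 3β-bromo-4α-hydroxy-10β-(triethylsilyloxy)-1αH,5βH,7αH-guaian-8β-yl 3,4-dimethoxybenzoate | COc1ccc(C(=O)O[C@@H]2C[C@](C)(O[Si](CC)(CC)CC)[C@@H]3C[C@H](Br)[C@@](C)(O)[C@H]3C[C@@H]2C(C)C)cc1OC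
F4 | step 4 | (4S,5S,7R)-4,5-epoxy-7,11-dihydrogermacrone | O=C1C/C(C)=C/CC[C@]4(C)O[C@H]4C[C@@H]1C(C)C
F5 | step 4 | (4S,5S,7S)-4,5-epoxy-7,11-dihydrogermacrone | O=C1C/C(C)=C/CC[C@]4(C)O[C@H]4C[C@H]1C(C)C
F6 | step 4 | (4S,5S,7R,8R)-4,5-epoxygermacr-1(10)E-en-8-ol | O[C@@H]1C/C(C)=C/CC[C@]4(C)O[C@H]4C[C@@H]1C(C)C
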